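**Plan**

- Ring labels: ring A carries the arm at C1, the CH2 bridge at C2, OH at C3 and OMe at C5. Ring B carries the arm at C1', OH at C3', the bridge at C4' and OMe at C5'. Rings C and D are the two 4-hydroxy-3-methoxyphenyl rings.
- First cut: the two arms (ring A C1–CH2–CH2–ring C and ring B C1'–CH2–CH2–ring D) are the same 1,2-diarylethane link. Each is cut between its two methylene carbons, leaving dialdehyde 18 and two copies of benzylphosphonate 21.
- Second cut: the bond between the bridge carbon and ring B C4', leaving a ring A phthalide (7) and a ring B aryllithium (12).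
- Forward: all four benzene rings are bought. Rings A and B are joined by aryllithium opening of the lactone, and the bridge carbonyl is reduced to CH2. Both arm carbons are then raised to aldehydes, rings C and D are attached in one double olefination, and one hydrogenation saturates both alkenes and frees all four phenols.
- Stereochemistry: the target has no stereocentre; the E alkenes of 24 and the racemic centre of 14 are transient.

Key step: step 14

Remark: 4-benzyloxy-3-methoxybenzyl alcohol (19) is taken as a catalogue compound. The ring B phenol is carried as a MOM ether only as far as it is needed to direct lithiation, and is then exchanged for benzyl so that a single hydrogenation finishes the synthesis.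

**Route**

Step 1
Reactants: 1 3,5-dimethoxybenzyl alcohol
Product: 2 2-bromo-3,5-dimethoxybenzyl alcohol
Conditions: NBS (1.0 equiv), CH2Cl2, 0 °C to rt
Reagents that add atoms: N-bromosuccinimide, O=C1CCC(=O)N1Br
Why: Electrophilic aromatic bromination should go to C2, which is para to one methoxy group and ortho to the other, because the site between the two methoxy groups is more hindered and the symmetry of 1 makes C2 and C6 equivalent.

Step 2
Reactants: 2 2-bromo-3,5-dimethoxybenzyl alcohol
Product: 5 5,7-dimethoxyphthalide, via dilithiated benzyl alkoxide 3 (not isolated), via hydroxy acid 4 (not isolated)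
Conditions: n-BuLi (2.2 equiv), THF, −78 °C; CO2; then 2 M HCl, rt
Reagents that add atoms: carbon dioxide, O=C=O
Why: Deprotonation of the alcohol and bromine–lithium exchange give dianion 3, and its carboxylation followed by acid-induced lactonisation of hydroxy acid 4 is the standard phthalide synthesis from 2-bromobenzyl alcohols.

Step 3
Reactants: 5 5,7-dimethoxyphthalide
Product: 6 7-hydroxy-5-methoxyphthalide
Conditions: BCl3 (1.5 equiv), CH2Cl2, −78 to 0 °C; H2O
Reagents that add atoms: none
Why: Chelation-controlled Lewis-acid ether cleavage, in which BCl3 bound to the lactone carbonyl reaches only the neighbouring C7 methoxy group, so the C5 methyl ether should survive.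

Step 4
Reactants: 6 7-hydroxy-5-methoxyphthalide
Product: 7 7-(benzyloxy)-5-methoxyphthalide
Conditions: BnBr, K2CO3, DMF, 60 °C
Reagents that add atoms: benzyl bromide, BrCc1ccccc1
Why: Williamson etherification of the phenoxide gives a benzyl ether that withstands aryllithium, acid and oxidant and is removed only in the last step.

Step 5
Reactants: 8 3-hydroxy-5-methoxybenzaldehyde
Product: 9 3-methoxy-5-(methoxymethoxy)benzaldehyde
Conditions: MOMCl, i-Pr2NEt, CH2Cl2, 0 °C to rt
Reagents that add atoms: chloromethyl methyl ether, COCCl
Why: O-alkylation of the phenol (MOM protection) installs the acetal ether that will later direct lithiation to C4'.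

Step 6
Reactants: 9 3-methoxy-5-(methoxymethoxy)benzaldehyde
Product: 10 [3-methoxy-5-(methoxymethoxy)phenyl]methanol
Conditions: NaBH4, MeOH, 0 °C; H2O
Reagents that add atoms: none
Why: Borohydride reduction of the aryl aldehyde brings the ring B arm carbon to the alcohol level, which is inert to the later silane reduction whereas an acetal would not be.

Step 7
Reactants: 10 [3-methoxy-5-(methoxymethoxy)phenyl]methanol
Product: 11 tert-butyl{[3-methoxy-5-(methoxymethoxy)benzyl]oxy}dimethylsilane
Conditions: TBSCl, imidazole, DMF, rt
Reagents that add atoms: tert-butyldimethylsilyl chloride, C[Si](C)(Cl)C(C)(C)C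
Why: Silylation of the primary alcohol gives a bulky, base-stable ether that does not compete as a directing group in the lithiation.

Step 8
Reactants: 11 tert-butyl{[3-methoxy-5-(methoxymethoxy)benzyl]oxy}dimethylsilane (1.2 equiv); 7 7-(benzyloxy)-5-methoxyphthalide
Product: 13 keto alcohol [2-(benzyloxy)-6-(hydroxymethyl)-4-methoxyphenyl][4-(tert-butyldimethylsilyloxymethyl)-2-methoxy-6-(methoxymethoxy)phenyl]methanone, via aryllithium 12 (not isolated)
Conditions: n-BuLi (1.1 equiv relative to 11), THF, 0 °C, 1 h; then 7, THF, −78 to −20 °C; aq NH4Cl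
Reagents that add atoms: none
Why: Directed ortho-metalation at C4', the site flanked by the OMe and OMOM groups, followed by aryllithium opening of the phthalide (nucleophilic acyl substitution) should stop after one addition because the resulting tetra-ortho-substituted benzophenone carbonyl is too hindered for a second attack.

Step 9
Reactants: 13 keto alcohol
Product: 16 2-[2-(benzyloxy)-6-(hydroxymethyl)-4-methoxybenzyl]-5-(hydroxymethyl)-3-methoxyphenol, via racemic phthalan 14 (not isolated), via protected diarylmethane 15 (not isolated)
Conditions: Et3SiH (5 equiv), CF3CO2H (10 equiv), CH2Cl2, 0 °C; evaporate; then 1 M HCl in MeOH, rt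
Reagents that add atoms: none
Why: Ionic hydrogenation of a diaryl ketone (Kursanov–Parnes reduction), in which protonated 13 is captured by its neighbouring hydroxymethyl group and reduced to phthalan 14, whose benzhydrylic C–O bond is activated by four ortho or para oxygen substituents and so re-ionises and is reduced again to diarylmethane 15 (as in the silane ring-opening of electron-rich 2-aryltetrahydrofurans), while the two primary benzylic alcohols are meta to every oxygen and do not ionise; methanolic HCl then removes the MOM and silyl ethers by acetal exchange and desilylation, and any of them lost already in the first stage converges on 16.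

Step 10
Reactants: 16 2-[2-(benzyloxy)-6-(hydroxymethyl)-4-methoxybenzyl]-5-(hydroxymethyl)-3-methoxyphenol
Product: 17 {3-(benzyloxy)-2-[2-(benzyloxy)-4-(hydroxymethyl)-6-methoxybenzyl]-5-methoxyphenyl}methanol
Conditions: BnBr (1.1 equiv), K2CO3, acetone, reflux
Reagents that add atoms: benzyl bromide, BrCc1ccccc1
Why: Chemoselective Williamson benzylation, since K2CO3 deprotonates only the phenol and the two primary alcohols stay free.

Step 11
Reactants: 17 {3-(benzyloxy)-2-[2-(benzyloxy)-4-(hydroxymethyl)-6-methoxybenzyl]-5-methoxyphenyl}methanol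
Product: 18 3-(benzyloxy)-2-[2-(benzyloxy)-4-formyl-6-methoxybenzyl]-5-methoxybenzaldehyde
Conditions: Dess–Martin periodinane (2.6 equiv), CH2Cl2, rt
Reagents that add atoms: none
Why: Dess–Martin oxidation should convert both primary benzylic alcohols to aldehydes without over-oxidation and leave the benzyl and methyl ethers untouched.

Step 12
Reactants: 19 [4-(benzyloxy)-3-methoxyphenyl]methanol
Product: 20 4-benzyloxy-3-methoxybenzyl chloride
Conditions: SOCl2, CH2Cl2, 0 °C to rt
Reagents that add atoms: thionyl chloride, ClS(Cl)=O
Why: Chlorodehydroxylation of the benzylic alcohol through its chlorosulfite gives a benzylic chloride that keeps better than the corresponding bromide.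

Step 13
Reactants: 20 4-benzyloxy-3-methoxybenzyl chloride
Product: 21 diethyl [4-(benzyloxy)-3-methoxybenzyl]phosphonate
Conditions: P(OEt)3 (neat, excess), 140 °C
Reagents that add atoms: triethyl phosphite, CCOP(OCC)OCC
Why: Michaelis–Arbuzov reaction of the activated benzylic chloride with triethyl phosphite, driven by loss of chloroethane.

Step 14
Reactants: 18 3-(benzyloxy)-2-[2-(benzyloxy)-4-formyl-6-methoxybenzyl]-5-methoxybenzaldehyde; 21 diethyl [4-(benzyloxy)-3-methoxybenzyl]phosphonate (2.6 equiv)
Product: 24 (E,E)-bis-stilbene in which each formyl group of 18 has become an (E)-CH=CH–[4-(benzyloxy)-3-methoxyphenyl] unit, via potassium phosphonate carbanion 22 (not isolated), via mono-stilbene aldehyde 23 (not isolated)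
Conditions: KOt-Bu (3.0 equiv), THF, 0 °C to rt; 1 M HCl work-up
Reagents that add atoms: none
Why: Deprotonation of 21 by KOt-Bu gives the phosphonate-stabilised benzylic carbanion 22, which adds to each formyl carbon to give a β-alkoxyphosphonate that closes to an oxaphosphetane and collapses with loss of diethyl phosphate, the unhindered ring B aldehyde reacting first (23) and the ring A aldehyde second. This is the Horner–Wadsworth–Emmons stilbene synthesis from a benzylphosphonate and aromatic aldehydes. No ring is closed and no stereocentre is created; reversible addition of the semi-stabilised carbanion should favour the E alkenes, whose geometry is in any case erased in step 15. The only selectivity needed is completeness of the double condensation, which is secured by the excess of 22, by the absence of enolisable or other electrophilic sites in 18 (only benzyl and methyl ethers are present), and by the ring A aldehyde having only one ortho substituent, a CH2 group. The regiochemistry of the skeleton was fixed in steps 3 and 8, so nothing else is at stake here.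

Step 15
Reactants: 24 (E,E)-bis-stilbene
Product: 25 2-{2-hydroxy-4-[2-(4-hydroxy-3-methoxyphenyl)ethyl]-6-methoxybenzyl}-3-[2-(4-hydroxy-3-methoxyphenyl)ethyl]-5-methoxyphenol (CNP0079001.0)
Conditions: H2 (1 atm), 10% Pd/C, THF–MeOH, rt
Reagents that add atoms: none
Why: Heterogeneous catalytic hydrogenation saturates both stilbene double bonds and hydrogenolyses the four aryl benzyl ethers in one operation, while the diarylmethane bridge and the methyl ethers are inert.

**Compound list**

1 | 3,5-dimethoxybenzyl alcohol | COc1cc(CO)cc(OC)c1 | starting material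
2 | 2-bromo-3,5-dimethoxybenzyl alcohol | COc1cc(CO)c(Br)c(OC)c1 | intermediate
3 | lithium (2-lithio-3,5-dimethoxyphenyl)methoxide, formed in the flask | [Li]OCc1cc(OC)cc(OC)c1[Li] | intermediate
4 | 2-(hydroxymethyl)-4,6-dimethoxybenzoic acid, formed in the flask | COc1cc(CO)c(C(=O)O)c(OC)c1 | intermediate
5 | 5,7-dimethoxyphthalide | COc1cc2c(c(OC)c1)C(=O)OC2 | intermediate
6 | 7-hydroxy-5-methoxyphthalide | COc1cc(O)c2c(c1)COC2=O | intermediate
7 | 7-(benzyloxy)-5-methoxyphthalide | COc1cc(OCc3ccccc3)c2c(c1)COC2=O | intermediate
8 | 3-hydroxy-5-methoxybenzaldehyde | COc1cc(O)cc(C=O)c1 | starting material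
9 | 3-methoxy-5-(methoxymethoxy)benzaldehyde | COCOc1cc(OC)cc(C=O)c1 | intermediate
10 | [3-methoxy-5-(methoxymethoxy)phenyl]methanol | COCOc1cc(OC)cc(CO)c1 | intermediate
11 | tert-butyl{[3-methoxy-5-(methoxymethoxy)benzyl]oxy}dimethylsilane | COCOc1cc(OC)cc(CO[Si](C)(C)C(C)(C)C)c1 | intermediate
12 | [4-(tert-butyldimethylsilyloxymethyl)-2-methoxy-6-(methoxymethoxy)phenyl]lithium, formed in the flask | [Li]c1c(OC)cc(CO[Si](C)(C)C(C)(C)C)cc1OCOC | intermediate
13 | [2-(benzyloxy)-6-(hydroxymethyl)-4-methoxyphenyl][4-(tert-butyldimethylsilyloxymethyl)-2-methoxy-6-(methoxymethoxy)phenyl]methanone | COc1cc(CO)c(C(=O)c2c(OC)cc(CO[Si](C)(C)C(C)(C)C)cc2OCOC)c(OCc2ccccc2)c1 | intermediate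
14 | racemic 7-(benzyloxy)-5-methoxy-1-[4-(tert-butyldimethylsilyloxymethyl)-2-methoxy-6-(methoxymethoxy)phenyl]-1,3-dihydro-2-benzofuran, formed in the flask | COc1cc2c(c(OCc3ccccc3)c1)C(OC2)c1c(OC)cc(CO[Si](C)(C)C(C)(C)C)cc1OCOC | intermediate
15 | {3-(benzyloxy)-2-[4-(tert-butyldimethylsilyloxymethyl)-2-methoxy-6-(methoxymethoxy)benzyl]-5-methoxyphenyl}methanol, formed in the flask | COc1cc(CO)c(Cc2c(OC)cc(CO[Si](C)(C)C(C)(C)C)cc2OCOC)c(OCc2ccccc2)c1 | intermediate
16 | 2-[2-(benzyloxy)-6-(hydroxymethyl)-4-methoxybenzyl]-5-(hydroxymethyl)-3-methoxyphenol | COc1cc(CO)c(Cc2c(OC)cc(CO)cc2O)c(OCc2ccccc2)c1 | intermediate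
17 | {3-(benzyloxy)-2-[2-(benzyloxy)-4-(hydroxymethyl)-6-methoxybenzyl]-5-methoxyphenyl}methanol | COc1cc(CO)c(Cc2c(OC)cc(CO)cc2OCc2ccccc2)c(OCc2ccccc2)c1 | intermediate
18 | 3-(benzyloxy)-2-[2-(benzyloxy)-4-formyl-6-methoxybenzyl]-5-methoxybenzaldehyde | COc1cc(C=O)c(Cc2c(OC)cc(C=O)cc2OCc2ccccc2)c(OCc2ccccc2)c1 | intermediate
19 | [4-(benzyloxy)-3-methoxyphenyl]methanol | COc1cc(CO)ccc1OCc1ccccc1 | starting material
20 | 4-benzyloxy-3-methoxybenzyl chloride | COc1cc(CCl)ccc1OCc1ccccc1 | intermediate
21 | diethyl [4-(benzyloxy)-3-methoxybenzyl]phosphonate | CCOP(=O)(Cc1ccc(OCc2ccccc2)c(OC)c1)OCC | intermediate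
22 | potassium salt of the benzylic carbanion of 21, formed in the flask | CCOP(=O)([CH-]c1ccc(OCc2ccccc2)c(OC)c1)OCC.[K+] | intermediate
23 | 3-(benzyloxy)-2-{2-(benzyloxy)-4-[(E)-2-(4-(benzyloxy)-3-methoxyphenyl)ethenyl]-6-methoxybenzyl}-5-methoxybenzaldehyde, formed in the flask | COc1cc(C=O)c(Cc2c(OC)cc(/C=C/c3ccc(OCc4ccccc4)c(OC)c3)cc2OCc2ccccc2)c(OCc2ccccc2)c1 | intermediate
24 | (E,E)-bis-stilbene: 1-(benzyloxy)-2-{2-(benzyloxy)-4-[(E)-2-(4-(benzyloxy)-3-methoxyphenyl)ethenyl]-6-methoxybenzyl}-3-[(E)-2-(4-(benzyloxy)-3-methoxyphenyl)ethenyl]-5-methoxybenzene | COc1cc(/C=C/c2ccc(OCc3ccccc3)c(OC)c2)c(Cc2c(OC)cc(/C=C/c3ccc(OCc4ccccc4)c(OC)c3)cc2OCc2ccccc2)c(OCc2ccccc2)c1 | intermediate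
25 | 2-{2-hydroxy-4-[2-(4-hydroxy-3-methoxyphenyl)ethyl]-6-methoxybenzyl}-3-[2-(4-hydroxy-3-methoxyphenyl)ethyl]-5-methoxyphenol (CNP0079001.0, achiral) | COc1cc(O)c(Cc2c(O)cc(CCc3ccc(O)c(OC)c3)cc2OC)c(CCc2ccc(O)c(OC)c2)c1 | target

**Step count and risks**

Total step count: 15. Longest linear sequence: 10 steps (steps 1–4, 8–11, 14, 15).

Steps most likely to fail:

1. Step 9. The reversible closure to the cyclic ether may hold back the second hydride transfer so that the reduction stalls. Alternatively, the acid may cut the electron-rich diarylmethyl link (retro-Friedel–Crafts) or strip the ring A benzyl ether before reduction is complete. The fallback sets out from 13 and avoids cations altogether. LiAlH4 in THF at 0 °C should give the racemic benzhydrol diol F1. Neutral hydrogenolysis (H2, Pd/C, EtOAc) should cleave its doubly benzylic, oxygen-activated C–OH bond much faster than the primary benzylic C–O bonds. It also removes the ring A benzyl ether, giving the ring A phenol diarylmethane F2. Methanolic HCl then removes the MOM and silyl ethers to give the tetraol F3. Double O-benzylation of its two phenols (BnBr 2.2 equiv, K2CO3, acetone) returns to the route at 17.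

2. Step 8. The hindered aryllithium may act as a base toward the lactone CH2 group, or add only sluggishly to the alkoxy-flanked lactone carbonyl, so that the union does not go to completion. The fallback sets out from 7 and replaces the lactone by an aldehyde electrophile. Reduction with i-Bu2AlH (toluene, −78 °C) should give the lactol F4. Its lithium alkoxide opens to a non-enolisable and far more electrophilic hydroxy aldehyde. Treatment with two equivalents of 12 (the first serving as base) should give the benzhydrol diol F1. Under the conditions of step 9, F1 enters the same ionic hydrogenation and returns to the route at 16.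

3. Step 3. Regiocontrol of the ether cleavage may be lost, through cleavage of the C5 methyl ether as well or through Lewis-acid opening of the lactone. The fallback sets out from 5 and separates cleavage from differentiation. Exhaustive demethylation with BBr3 (CH2Cl2, −78 °C to rt) should give 5,7-dihydroxyphthalide F5. Mono-methylation with MeI (1.0 equiv) and K2CO3 in acetone should then occur at the C5 hydroxyl, because the C7 hydroxyl is hydrogen-bonded to the lactone carbonyl and much less nucleophilic. This returns to the route at 6.

Further compounds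
F1 | step 9 | racemic [2-(benzyloxy)-6-(hydroxymethyl)-4-methoxyphenyl][4-(tert-butyldimethylsilyloxymethyl)-2-methoxy-6-(methoxymethoxy)phenyl]methanol | COc1cc(CO)c(C(O)c2c(OC)cc(CO[Si](C)(C)C(C)(C)C)cc2OCOC)c(OCc2ccccc2)c1
F2 | step 9 | 2-[4-(tert-butyldimethylsilyloxymethyl)-2-methoxy-6-(methoxymethoxy)benzyl]-3-(hydroxymethyl)-5-methoxyphenol | COc1cc(CO)c(Cc2c(OC)cc(CO[Si](C)(C)C(C)(C)C)cc2OCOC)c(O)c1
F3 | step 9 | 2-[2-hydroxy-4-(hydroxymethyl)-6-methoxybenzyl]-3-(hydroxymethyl)-5-methoxyphenol | COc1cc(CO)c(Cc2c(OC)cc(CO)cc2O)c(O)c1
F4 | step 8 | racemic 7-(benzyloxy)-5-methoxy-1,3-dihydro-2-benzofuran-1-ol | COc1cc(OCc3ccccc3)c2c(c1)COC2O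
F5 | step 3 | 5,7-dihydroxyphthalide | Oc1cc(O)c2c(c1)COC2=O
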